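**Plan**

1. Germacrane numbering is used: C1 furanone C=O, C2, C3 (furanone C–O), C4(=C15H2), C5(OH), C6(O‑lactone), C7, C8(ester), C9, C10(Me, O), C11(=C13H2), C12 lactone C=O. The retrosynthesis cuts, in order: the C8 ester and the silyl ethers; C6–C7 and C11–C12 together (the lactone C12–O6 bond closes on acidification), which leaves an open allenyl aldehyde and CO2; O10–C3 of the furanone; and C1–C2, which leaves a C2–C6 alkyne and a C1/C7–C10 lactone.
2. Forward: two chiral‑pool fragments are joined at C1–C2 (acetylide on lactone) and the furanone ring is closed first. One operation then closes the ten‑membered carbocycle and builds the α‑methylene lactone from allene, CO2 and aldehyde. The isobutyrate goes on last.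
3. Enabling feature: the flat five‑membered furanone ring (O, C3, C2, C1, C10, i.e. the 3,10‑oxygen bridge with quaternary C10) holds the C4–C6 arm and the C9–C7 arm on the same side, so the terminal allene C7=C11=C13 faces the C6 aldehyde. The central allene carbon C11 takes up CO2 as C12, and the resulting allylmetal delivers C7 to C6.
4. Stereochemistry: C5 from methyl (R)‑glycerate acetonide, C10 from (R)‑citramalic acid, C8 from a Noyori transfer hydrogenation, C6 and C7 in the key step (Felkin–Anh addition next to C5–OTBS; chair allyl transfer giving the cis lactone).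

Key step: step 13

Remark: in germacrane numbering the given structure is 5S,6R,7R,8R,10R, which places H6 and H7 cis on the lactone and the C5 and C6 oxygens anti; the route is built for this isomer.

**Route**

Step 1
Reactants: 1 methyl (R)-2,2-dimethyl-1,3-dioxolane-4-carboxylate; 2 ethynyltrimethylsilane
Product: 4 (R)-1-(2,2-dimethyl-1,3-dioxolan-4-yl)-3-(trimethylsilyl)prop-2-yn-1-one, via lithium (trimethylsilyl)acetylide 3 (not isolated)
Conditions: 2, n-BuLi, THF, −78 °C; BF3·OEt2, −78 °C; then 1; aq. NH4Cl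
Reagents that add atoms: none
Why: BF3-promoted acylation of a lithium acetylide by an ester should stop at the ynone because the tetrahedral adduct survives at −78 °C until the quench, and the C5 stereocentre comes unchanged from the chiral pool.

Step 2
Reactants: 4 ynone
Product: 5 (S)-2,2-dimethyl-4-[4-(trimethylsilyl)but-1-en-3-yn-2-yl]-1,3-dioxolane
Conditions: Ph3PCH3Br, KN(SiMe3)2, THF, 0 °C; then 4, −78 → 0 °C
Reagents that add atoms: methyltriphenylphosphonium bromide, C[P+](c1ccccc1)(c1ccccc1)c1ccccc1.[Br-]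
Why: Wittig methylenation with the salt-free ylide at low temperature should convert the C4 ketone into the C4=C15 alkene faster than it enolises the α-alkoxy centre C5.

Step 3
Reactants: 5 silylated enyne acetonide
Product: 7 (S)-3-methylidenepent-4-yne-1,2-diol, via terminal alkyne acetonide 6 (not isolated)
Conditions: K2CO3 (0.2 equiv), MeOH, 0 °C → rt; then Dowex 50WX8 (H+ form), 40 °C; filter, concentrate
Reagents that add atoms: none
Why: Carbonate-catalysed methanolysis of the alkynyl C–Si bond followed by acid-catalysed transketalisation of the acetonide should remove both masking groups in one flask without touching the enyne or C5.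

Step 4
Reactants: 7 enyne diol
Product: 9 (S)-2-(tert-butyldimethylsilyloxy)-3-methylidene-1-(triethylsilyloxy)pent-4-yne, via primary triethylsilyl ether 8 (not isolated)
Conditions: Et3SiCl (1.0 equiv), imidazole, DMF, −40 °C; then t-BuMe2SiCl, DMAP (cat.), −40 °C → rt
Reagents that add atoms: chlorotriethylsilane, CC[Si](Cl)(CC)CC; tert-butylchlorodimethylsilane, CC(C)(C)[Si](C)(C)Cl
Why: Sequential silylation should place the labile TES group on the primary C6 hydroxyl (primary reacts faster than secondary) and the robust TBS group on the allylic C5 hydroxyl.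

Step 5
Reactants: 10 (R)-citramalic acid
Product: 11 2-[(4R)-2,2,4-trimethyl-5-oxo-1,3-dioxolan-4-yl]acetic acid
Conditions: 2,2-dimethoxypropane, TsOH·H2O (cat.), rt
Reagents that add atoms: 2,2-dimethoxypropane, COC(C)(C)OC
Why: Ketalisation should engage the α-hydroxy acid selectively as the five-membered 1,3-dioxolan-4-one and leave the CH2CO2H group free, with C10 taken from the chiral pool.

Step 6
Reactants: 11 dioxolanone acid; 12 tert-butyldimethyl(prop-2-yn-1-yloxy)silane
Product: 14 (5R)-5-[5-(tert-butyldimethylsilyloxy)-2-oxopent-3-yn-1-yl]-2,2,5-trimethyl-1,3-dioxolan-4-one, via acid chloride 13 (not isolated)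
Conditions: (COCl)2, DMF (cat.), CH2Cl2, 0 °C → rt; concentrate; then 12, PdCl2(PPh3)2 (2 mol %), CuI (4 mol %), Et3N, THF, rt
Reagents that add atoms: none
Why: Acyl Sonogashira coupling of the acid chloride with the terminal alkyne should give the ynone (C8 carbonyl, C7≡C11, C13 as CH2OTBS) without opening the dioxolanone.

Step 7
Reactants: 14 ynone
Product: 16 (3R,5R)-3-hydroxy-5-(3-hydroxyprop-1-yn-1-yl)-3-methyloxolan-2-one, via propargylic alcohol 15 (not isolated)
Conditions: Ru[(R,R)-TsDPEN](p-cymene) (1 mol %), i-PrOH, rt; then TsOH·H2O (cat.), MeOH, rt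
Reagents that add atoms: none
Why: Noyori asymmetric transfer hydrogenation of the ynone should set C8 as R under catalyst control (alkynyl versus alkyl differentiation by the (R,R)-ligand), and acid then drives transesterification to the γ-lactone with loss of acetone and of the TBS group.

Step 8
Reactants: 16 propargylic alcohol lactone
Product: 19 (3R,5R)-3-hydroxy-3-methyl-5-(propa-1,2-dien-1-yl)oxolan-2-one, via N-propargyl sulfonylhydrazide 17 (not isolated), via propargyl diazene 18 (not isolated)
Conditions: PPh3, DEAD, THF, −15 °C; 2-nitrobenzenesulfonylhydrazide, −15 → 23 °C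
Reagents that add atoms: none
Why: Myers allene synthesis, in which Mitsunobu substitution of the primary propargylic hydroxyl by the sulfonylhydrazide, loss of sulfinic acid and retro-ene loss of N2 from the propargyl diazene should give the terminal allene C7=C11=C13 while the tertiary alcohol and C8 stay untouched.

Step 9
Reactants: 9 C2–C6 alkyne; 19 allenyl lactone
Product: 21 (2S,7R,9R)-2-(tert-butyldimethylsilyloxy)-7,9-dihydroxy-7-methyl-3-methylidene-1-(triethylsilyloxy)dodeca-10,11-dien-4-yn-6-one, via lithium acetylide 20 (not isolated)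
Conditions: 9, n-BuLi, THF, −78 °C; added to 19 pretreated with LiN(SiMe3)2 (1.0 equiv), THF, −78 → −40 °C; aq. NH4Cl
Reagents that add atoms: none
Why: Addition of a lithium acetylide to a γ-lactone should stop after one addition because the lactol alkoxide is stable at low temperature, which forms the C1–C2 bond of the α′-hydroxy ynone and frees the C8 hydroxyl.

Step 10
Reactants: 21 ynone diol
Product: 22 (2S,7R,9R)-2-(tert-butyldimethylsilyloxy)-7-hydroxy-7-methyl-3-methylidene-1,9-bis(triethylsilyloxy)dodeca-10,11-dien-4-yn-6-one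
Conditions: Et3SiCl, imidazole, DMAP (cat.), CH2Cl2, 0 °C
Reagents that add atoms: chlorotriethylsilane, CC[Si](Cl)(CC)CC
Why: Silylation should discriminate the secondary C8 hydroxyl from the tertiary C10 hydroxyl, which must stay free for the furanone closure.

Step 11
Reactants: 22 α′-hydroxy ynone
Product: 24 (R)-5-[(S)-3-(tert-butyldimethylsilyloxy)-4-(triethylsilyloxy)but-1-en-2-yl]-2-methyl-2-[(R)-2-(triethylsilyloxy)penta-3,4-dien-1-yl]furan-3(2H)-one, via diethylamino enone 23 (not isolated)
Conditions: Et2NH, EtOH, rt; then AcOH, rt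
Reagents that add atoms: none
Why: Conjugate addition of the amine to the ynone followed by 5-exo-trig addition–elimination of the C10 hydroxyl at C3 (net 5-endo-dig oxa-Michael addition) is the standard closure of α′-hydroxy ynones to 3(2H)-furanones and should tolerate the allene and the silyl ethers.

Step 12
Reactants: 24 furanone with primary TES ether
Product: 25 (S)-2-(tert-butyldimethylsilyloxy)-3-{(R)-5-methyl-4-oxo-5-[(R)-2-(triethylsilyloxy)penta-3,4-dien-1-yl]-4,5-dihydrofuran-2-yl}but-3-enal
Conditions: (COCl)2, DMSO, CH2Cl2, −78 °C; 24, −78 → −30 °C; i-Pr2NEt, −78 → −20 °C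
Reagents that add atoms: none
Why: Under Swern conditions a primary TES ether is oxidised directly to the aldehyde (oxidative desilylation) while secondary TES and TBS ethers survive, so the labile α-silyloxy aldehyde at C6 is made in one operation and used at once.

Step 13
Reactants: 25 allenyl aldehyde; 26 carbon dioxide
Product: 29 (5S,6R,7S,8R,10R)-5-(tert-butyldimethylsilyloxy)-1-oxo-8-(triethylsilyloxy)-3,10-epoxygermacra-2,4(15),11(13)-trien-12,6-olide, via oxanickelacycle 27 (not isolated), via hydroxy acid 28 (not isolated)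
Conditions: Ni(cod)2 (2 equiv), DBU (4 equiv), CO2 (1 atm), THF, 0 °C, 25 added over 8 h (final 3 mM); then 0.5 M HCl, 0 °C; PPTS (cat.), CH2Cl2, rt
Reagents that add atoms: none
Why: Proposed new method: zerovalent nickel (Ni(cod)2/DBU) should couple CO2 with the terminal C11=C13 π-bond of the allene by oxidative cyclisation (C11–C12 bond) to give the divalent-nickel oxanickelacycle 27, an allylnickel carboxylate whose γ-carbon C7 then adds to the tethered aldehyde carbon C6 through a six-membered chair with nickel on C13 and on the carbonyl oxygen (C6–C7 bond); acid releases hydroxy acid 28, which lactonises. The closest known reaction type is the Ni(cod)2/DBU-mediated carboxylation of terminal allenes with CO2 in which the oxanickelacycle is trapped by an aldehyde, between molecules or within one molecule to give five- and six-membered rings; the extension is the medium ring. The ten-membered carbocycle (nine-membered when counted through the furanone oxygen) closes by intramolecular carbonyl allylation, exo at the aldehyde and SE2′ at the allyl unit, and the lactone then closes by 5-exo-trig acyl substitution of the C6 hydroxyl on the C12 carboxyl. C6 should follow from Felkin–Anh attack anti to the C5–OTBS bond (5,6-anti), and C7 from the chair in which C8 lies cis to the nickel-bearing C13 (CO2 enters on the allene face away from C8 and allylic strain against the carboxylate keeps this geometry), which gives the syn adduct and hence the cis-fused lactone with the C8 silyloxy group in the inside position and the tether on the reacting face. The step needs CO2 uptake at the allene and not at the 2-alkenylfuranone diene (terminal allenes react at 0 °C, the electron-poor cross-conjugated diene should not), attack through C7 and not C13 (nickel sits on the primary carbon of the chelate), no β-elimination or 8,12-lactone at C8 (its oxygen is a silyl ether, so only the C6 hydroxyl can lactonise), an intact C5 centre (DBU is bound to nickel and CO2), and ring closure instead of oligomerisation (slow addition at high dilution, both arms held syn by the furanone ring with quaternary C10).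

Step 14
Reactants: 29 bis-silylated lactone
Product: 30 (5S,6R,7R,8R,10R)-5-(tert-butyldimethylsilyloxy)-8-hydroxy-1-oxo-3,10-epoxygermacra-2,4(15),11(13)-trien-12,6-olide
Conditions: PPTS, MeOH/CH2Cl2, 0 °C
Reagents that add atoms: none
Why: Acid-catalysed methanolysis should cleave the secondary TES ether at C8 much faster than the hindered secondary TBS ether at C5.

Step 15
Reactants: 30 C8 alcohol
Product: 31 (5S,6R,7R,8R,10R)-5-(tert-butyldimethylsilyloxy)-8-(2-methylpropanoyloxy)-1-oxo-3,10-epoxygermacra-2,4(15),11(13)-trien-12,6-olide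
Conditions: (i-PrCO)2O, pyridine, DMAP (cat.), CH2Cl2, 0 °C → rt
Reagents that add atoms: isobutyric anhydride, CC(C)C(=O)OC(=O)C(C)C
Why: DMAP-catalysed acylation (Steglich-type acyl transfer) of the only free hydroxyl should install the C8 isobutyrate.

Step 16
Reactants: 31 TBS ether of the target
Product: 32 (5S,6R,7R,8R,10R)-5-hydroxy-8-(2-methylpropanoyloxy)-1-oxo-3,10-epoxygermacra-2,4(15),11(13)-trien-12,6-olide
Conditions: HF·pyridine, pyridine, THF, 0 °C → rt
Reagents that add atoms: none
Why: Buffered fluoride desilylation should free the C5 hydroxyl without affecting the ester, the α-methylene lactone or the furanone.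

**Compound list**

1 | methyl (R)-2,2-dimethyl-1,3-dioxolane-4-carboxylate | COC(=O)[C@H]1COC(C)(C)O1 | starting material
2 | ethynyltrimethylsilane | C#C[Si](C)(C)C | starting material
3 | lithium (trimethylsilyl)acetylide (not isolated) | [Li]C#C[Si](C)(C)C | intermediate
4 | (R)-1-(2,2-dimethyl-1,3-dioxolan-4-yl)-3-(trimethylsilyl)prop-2-yn-1-one | C[Si](C)(C)C#CC(=O)[C@H]1COC(C)(C)O1 | intermediate
5 | (S)-2,2-dimethyl-4-[4-(trimethylsilyl)but-1-en-3-yn-2-yl]-1,3-dioxolane | C[Si](C)(C)C#CC(=C)[C@H]1COC(C)(C)O1 | intermediate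
6 | (S)-4-(but-1-en-3-yn-2-yl)-2,2-dimethyl-1,3-dioxolane (not isolated) | C#CC(=C)[C@H]1COC(C)(C)O1 | intermediate
7 | (S)-3-methylidenepent-4-yne-1,2-diol | C#CC(=C)[C@H](O)CO | intermediate
8 | (S)-3-methylidene-1-(triethylsilyloxy)pent-4-yn-2-ol (not isolated) | C#CC(=C)[C@H](O)CO[Si](CC)(CC)CC | intermediate
9 | (S)-2-(tert-butyldimethylsilyloxy)-3-methylidene-1-(triethylsilyloxy)pent-4-yne | C#CC(=C)[C@H](O[Si](C)(C)C(C)(C)C)CO[Si](CC)(CC)CC | intermediate
10 | (R)-citramalic acid, (R)-2-hydroxy-2-methylbutanedioic acid | OC(=O)C[C@@](C)(O)C(=O)O | starting material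
11 | 2-[(4R)-2,2,4-trimethyl-5-oxo-1,3-dioxolan-4-yl]acetic acid | OC(=O)C[C@@]1(C)OC(C)(C)OC1=O | intermediate
12 | tert-butyldimethyl(prop-2-yn-1-yloxy)silane | C#CCO[Si](C)(C)C(C)(C)C | starting material
13 | 2-[(4R)-2,2,4-trimethyl-5-oxo-1,3-dioxolan-4-yl]acetyl chloride (not isolated) | ClC(=O)C[C@@]1(C)OC(C)(C)OC1=O | intermediate
14 | (5R)-5-[5-(tert-butyldimethylsilyloxy)-2-oxopent-3-yn-1-yl]-2,2,5-trimethyl-1,3-dioxolan-4-one | CC(C)(C)[Si](C)(C)OCC#CC(=O)C[C@@]1(C)OC(C)(C)OC1=O | intermediate
15 | (5R)-5-[(2R)-5-(tert-butyldimethylsilyloxy)-2-hydroxypent-3-yn-1-yl]-2,2,5-trimethyl-1,3-dioxolan-4-one (not isolated) | CC(C)(C)[Si](C)(C)OCC#C[C@H](O)C[C@@]1(C)OC(C)(C)OC1=O | intermediate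
16 | (3R,5R)-3-hydroxy-5-(3-hydroxyprop-1-yn-1-yl)-3-methyloxolan-2-one | OCC#C[C@H]1C[C@@](C)(O)C(=O)O1 | intermediate
17 | N-{3-[(2R,4R)-4-hydroxy-4-methyl-5-oxooxolan-2-yl]prop-2-yn-1-yl}-2-nitrobenzenesulfonohydrazide (not isolated) | NN(CC#C[C@H]1C[C@@](C)(O)C(=O)O1)S(=O)(=O)c1ccccc1[N+](=O)[O-] | intermediate
18 | (3R,5R)-5-(3-diazenylprop-1-yn-1-yl)-3-hydroxy-3-methyloxolan-2-one (not isolated) | N=NCC#C[C@H]1C[C@@](C)(O)C(=O)O1 | intermediate
19 | (3R,5R)-3-hydroxy-3-methyl-5-(propa-1,2-dien-1-yl)oxolan-2-one | C=C=C[C@H]1C[C@@](C)(O)C(=O)O1 | intermediate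
20 | lithium acetylide of 9 (not isolated) | [Li]C#CC(=C)[C@H](O[Si](C)(C)C(C)(C)C)CO[Si](CC)(CC)CC | intermediate
21 | (2S,7R,9R)-2-(tert-butyldimethylsilyloxy)-7,9-dihydroxy-7-methyl-3-methylidene-1-(triethylsilyloxy)dodeca-10,11-dien-4-yn-6-one | C=C=C[C@H](O)C[C@@](C)(O)C(=O)C#CC(=C)[C@H](O[Si](C)(C)C(C)(C)C)CO[Si](CC)(CC)CC | intermediate
22 | (2S,7R,9R)-2-(tert-butyldimethylsilyloxy)-7-hydroxy-7-methyl-3-methylidene-1,9-bis(triethylsilyloxy)dodeca-10,11-dien-4-yn-6-one | C=C=C[C@H](O[Si](CC)(CC)CC)C[C@@](C)(O)C(=O)C#CC(=C)[C@H](O[Si](C)(C)C(C)(C)C)CO[Si](CC)(CC)CC | intermediate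
23 | (2S,7R,9R)-2-(tert-butyldimethylsilyloxy)-4-(diethylamino)-7-hydroxy-7-methyl-3-methylidene-1,9-bis(triethylsilyloxy)dodeca-4,10,11-trien-6-one (not isolated) | C=C=C[C@H](O[Si](CC)(CC)CC)C[C@@](C)(O)C(=O)C=C(N(CC)CC)C(=C)[C@H](O[Si](C)(C)C(C)(C)C)CO[Si](CC)(CC)CC | intermediate
24 | (R)-5-[(S)-3-(tert-butyldimethylsilyloxy)-4-(triethylsilyloxy)but-1-en-2-yl]-2-methyl-2-[(R)-2-(triethylsilyloxy)penta-3,4-dien-1-yl]furan-3(2H)-one | C=C=C[C@H](O[Si](CC)(CC)CC)C[C@@]1(C)OC(=CC1=O)C(=C)[C@H](O[Si](C)(C)C(C)(C)C)CO[Si](CC)(CC)CC | intermediate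
25 | (S)-2-(tert-butyldimethylsilyloxy)-3-{(R)-5-methyl-4-oxo-5-[(R)-2-(triethylsilyloxy)penta-3,4-dien-1-yl]-4,5-dihydrofuran-2-yl}but-3-enal | C=C=C[C@H](O[Si](CC)(CC)CC)C[C@@]1(C)OC(=CC1=O)C(=C)[C@H](O[Si](C)(C)C(C)(C)C)C=O | intermediate
26 | carbon dioxide | O=C=O | starting material
27 | oxanickelacycle of 25 and CO2: 1-oxa-2-nickelacyclopentan-5-one with the C7 alkylidene on C11, C8 cis to C13 (DBU ligands omitted; not isolated) | O=C1O[Ni]C/C1=C\[C@H](O[Si](CC)(CC)CC)C[C@@]1(C)OC(=CC1=O)C(=C)[C@H](O[Si](C)(C)C(C)(C)C)C=O | intermediate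
28 | (5S,6R,7S,8R,10R)-5-(tert-butyldimethylsilyloxy)-6-hydroxy-1-oxo-8-(triethylsilyloxy)-3,10-epoxygermacra-2,4(15),11(13)-trien-12-oic acid (not isolated; 7S only through the CIP effect of the C8 silyl ether) | C=C(C(=O)O)[C@@H]1[C@H](O[Si](CC)(CC)CC)C[C@@]2(C)OC(=CC2=O)C(=C)[C@H](O[Si](C)(C)C(C)(C)C)[C@@H]1O | intermediate
29 | (5S,6R,7S,8R,10R)-5-(tert-butyldimethylsilyloxy)-1-oxo-8-(triethylsilyloxy)-3,10-epoxygermacra-2,4(15),11(13)-trien-12,6-olide (7S only through the CIP effect of the C8 silyl ether) | C=C1C(=O)O[C@@H]2[C@H]1[C@H](O[Si](CC)(CC)CC)C[C@@]1(C)OC(=CC1=O)C(=C)[C@@H]2O[Si](C)(C)C(C)(C)C | intermediate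
30 | (5S,6R,7R,8R,10R)-5-(tert-butyldimethylsilyloxy)-8-hydroxy-1-oxo-3,10-epoxygermacra-2,4(15),11(13)-trien-12,6-olide | C=C1C(=O)O[C@@H]2[C@H]1[C@H](O)C[C@@]1(C)OC(=CC1=O)C(=C)[C@@H]2O[Si](C)(C)C(C)(C)C | intermediate
31 | (5S,6R,7R,8R,10R)-5-(tert-butyldimethylsilyloxy)-8-(2-methylpropanoyloxy)-1-oxo-3,10-epoxygermacra-2,4(15),11(13)-trien-12,6-olide | C=C1C(=O)O[C@@H]2[C@H]1[C@H](OC(=O)C(C)C)C[C@@]1(C)OC(=CC1=O)C(=C)[C@@H]2O[Si](C)(C)C(C)(C)C | intermediate
32 | (5S,6R,7R,8R,10R)-5-hydroxy-8-(2-methylpropanoyloxy)-1-oxo-3,10-epoxygermacra-2,4(15),11(13)-trien-12,6-olide (CNP0384113.1) | C=C1C(=O)O[C@@H]2[C@H]1[C@H](OC(=O)C(C)C)C[C@@]1(C)OC(=CC1=O)C(=C)[C@@H]2O | target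

**Step count and risks**

Total step count: 16. Longest linear sequence: 12 steps (steps 1–4 or steps 5–8, followed by steps 9–16).

Steps most likely to fail:

1. Step 13 (proposed new method). The allylnickel carboxylate may be protonated or may oligomerise before it reaches the aldehyde, it may attack through C13, or the base may epimerise C5 and move the C4(15) double bond into conjugation. The fallback sets out from 25 and returns at 29, and forms the two bonds in separate known operations. Platinum-catalysed diboration of the terminal allene π-bond (B2pin2, Pt(dba)2/PCy3, toluene, 50 °C) should give the (Z)-2-boryl allylboronate aldehyde F1. This closes the ten-membered ring without base by intramolecular allylboration through the same chair (C6–C7 bond, syn adduct) and gives, after work-up, the borylated macrocyclic homoallylic alcohol F2. Iododeboronation (NaOMe, then I2, THF, −78 °C) gives the vinyl iodide F3. Carbonylative lactonisation (Pd(PPh3)4, CO 1 atm, K2CO3, THF, 50 °C) then forms the C11–C12 bond and the lactone, which is 29.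

2. Step 12. Base-induced epimerisation at C5 or migration of the 4(15) double bond into conjugation may occur during collapse of the alkoxysulfonium ylide, and the secondary TES group may be partly lost. The fallback sets out from 24 and returns at 25, and separates unmasking from oxidation. Partial methanolysis (PPTS, MeOH/CH2Cl2, −20 °C; the primary TES ether is cleaved faster than the secondary one) gives the primary alcohol F4. This is oxidised without any amine base (Dess–Martin periodinane, NaHCO3, CH2Cl2, 0 °C) to 25, which is used at once.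

3. Step 9. Addition to the alkoxide-bearing lactone may be incomplete, or the acetylide may add a second time once the lactol opens. The fallback sets out from 19 and returns at 22, so steps 9 and 10 are bypassed. Aminolysis of the lactone with MeNH(OMe)·HCl/AlMe3 (CH2Cl2, 0 °C) gives the dihydroxy Weinreb amide F5. Silylation of the secondary hydroxyl (Et3SiCl, imidazole, CH2Cl2, 0 °C) gives the silylated Weinreb amide F6. Addition of lithium acetylide 20 (2.2 equiv, THF, −78 → 0 °C) then gives 22, because the chelated tetrahedral adduct excludes a second addition.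

Further compounds
F1 | step 13 | (S)-2-(tert-butyldimethylsilyloxy)-3-{(R)-5-methyl-4-oxo-5-[(R,Z)-4,5-bis(4,4,5,5-tetramethyl-1,3,2-dioxaborolan-2-yl)-2-(triethylsilyloxy)pent-3-en-1-yl]-4,5-dihydrofuran-2-yl}but-3-enal | CC1(C)OB(OC1(C)C)C/C(B1OC(C)(C)C(C)(C)O1)=C\[C@H](O[Si](CC)(CC)CC)C[C@@]1(C)OC(=CC1=O)C(=C)[C@H](O[Si](C)(C)C(C)(C)C)C=O
F2 | step 13 | analogue of 28 with a 4,4,5,5-tetramethyl-1,3,2-dioxaborolan-2-yl group on C11 in place of CO2H (configuration at C5–C8 and C10 as in 28) | C=C(B1OC(C)(C)C(C)(C)O1)[C@@H]1[C@H](O[Si](CC)(CC)CC)C[C@@]2(C)OC(=CC2=O)C(=C)[C@H](O[Si](C)(C)C(C)(C)C)[C@@H]1O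
F3 | step 13 | analogue of 28 with iodine on C11 in place of CO2H (configuration at C5–C8 and C10 as in 28) | C=C(I)[C@@H]1[C@H](O[Si](CC)(CC)CC)C[C@@]2(C)OC(=CC2=O)C(=C)[C@H](O[Si](C)(C)C(C)(C)C)[C@@H]1O
F4 | step 12 | (R)-5-[(S)-3-(tert-butyldimethylsilyloxy)-4-hydroxybut-1-en-2-yl]-2-methyl-2-[(R)-2-(triethylsilyloxy)penta-3,4-dien-1-yl]furan-3(2H)-one | C=C=C[C@H](O[Si](CC)(CC)CC)C[C@@]1(C)OC(=CC1=O)C(=C)[C@H](O[Si](C)(C)C(C)(C)C)CO
F5 | step 9 | (2R,4R)-2,4-dihydroxy-N-methoxy-N,2-dimethylhepta-5,6-dienamide | C=C=C[C@H](O)C[C@@](C)(O)C(=O)N(C)OC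
F6 | step 9 | (2R,4R)-2-hydroxy-N-methoxy-N,2-dimethyl-4-(triethylsilyloxy)hepta-5,6-dienamide | C=C=C[C@H](O[Si](CC)(CC)CC)C[C@@](C)(O)C(=O)N(C)OC
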